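The next run needs one change.

all flasks: gas phase 9.5 mM (held)
- south-west: substrate 0.025 M; run made earlier
- north-east: substrate 0.10 M; run made earlier
- flask: substrate 0.050 M; time 25 min

- south-west (time / min: target / %, substrate / %): 2.50: 6, 94; 6.00: 15, 88; 12.0: 19, 73; 30.0: 28, 59
- north-east (time / min: target / %, substrate / %): 8.00: 13, 81; 15.0: 21, 71; 25.0: 23, 64; 30.0: 28, 57

(readings scatter by 2 percentage points)

- at the start none of the gas phase is in solution

- theta: doubling the saturation concentration of gas phase, all else as stated
- delta: doubling the transfer coefficient of the gas phase, all else as stated

- amount of target at 25 min, in percent of the substrate charged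
- the change that raises the amount of target at 25 min, in percent of the substrate charged most ("none" if none brings more than 2 percentage points) (theta / delta / none)
- amount of target at 25 min, in percent of the substrate charged, after delta

1. Working with the fraction left, the south-west run gives 0.0213 min⁻¹ at 6.00 min and the north-east run gives 0.0263 min⁻¹ at 8.00 min. Their mean, 0.0238 min⁻¹, is the early left-rate, the logarithm of one over the fraction of substrate left, divided by the time. The charges differ 4.00-fold and the two values differ by 0.00500 min⁻¹, so early on the substrate looks pseudo-first-order and the 0.050 M flask can share this rate.

2. This rate leaves 94.2% at 2.50 min, and the south-west run reads 94%. Although no gas is in solution at the start, no lag shows in the south-west run, so delta promises little, and my reckoning puts target after delta a little above the figure reached below.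

3. At 25 min the rate leaves 55.2%, but the north-east run reads 64%, so the loss of substrate slows in that run, and that reading serves for the flask.

4. At 30.0 min target makes up 66.7% of the substrate gone in the two runs, which puts target in the flask at 24.0%.

5. The south-west and north-east runs both used 9.5 mM, so theta is an untested bet on the rate following dissolved gas, but it is the change to charge.

The forecast gives 25%, above my figure, with theta best and 25.5% after delta, holding that “the gas dissolves quickly compared with reaction”.

The flask gives 25.9%. The best change is theta, worth 14 percentage points against 0.32 points for delta, and delta yields 26.3%.

    gas phase ⇌ dissolved gas, rate k1*(csat - [dissolved gas]) (kL = 2.30 min⁻¹)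
    substrate + dissolved gas ⇌ target (K = 81.0 M⁻¹, k = 3.20 M⁻¹ min⁻¹)
    target ⇌ isomer of the product (K = 1.10, k = 0.0380 min⁻¹)

The early left-rate gives 74.3% for the asked flask at 12.5 min, where 75.5% of the substrate stands, while at 25.0 min the flask holds 61.9% against the 55.2% that rate gives. The neighbour flask, the same charge read at 6.0 min, takes the same reckoning: the rate gives 86.7%, and that flask holds 87%. Of the 13.4% gone there, target is 12.1% and the isomer of the product 1.32%.

The readings stem from a simulated flask with made-up constants; scatter was added.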